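**Plan**

1. Retrosynthetic cuts, in order: C6''=C7'' (Wittig); C4''–C5'' together with the C2''–O bond of an allyl vinyl ether (Claisen); the C2''–O bond itself (ene oxygenation of a prenyl group); C2''=C3'' of the prenyl group (cross-metathesis); C6–C1'' (aromatic Claisen from O5).
2. Enabling feature: the side-chain segment C1''–C2''=C3''(CH3)–C4''–C5''–C6'', an E-trisubstituted alkene separated from C6'' by two sp3 carbons. This is the γ,δ-unsaturated carbonyl pattern left by a [3,3] shift of a vinyl ether on a 2-methylallylic carbinol. On ring A (C5–C8), C6 is the only free position ortho to O5.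
3. Forward: both rings are bought intact in (S)-pinocembrin and no ring is formed. The chain grows C6-allyl → prenyl → C2'' carbinol → vinyl ether → C6'' aldehyde → geranyl.
4. Stereochemistry: C2 (S) comes from (S)-pinocembrin and is kept by avoiding strong base. The 2''E geometry comes from the chair transition state of the Claisen step. The transient C2'' carbinol centre needs no control.
5. Phenols: O7 is carried as a TIPS ether; O5 first as the migrating allyl ether, then as a TBS ether. Both come off together with buffered fluoride.

Key step: step 8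

Remark: (S)-pinocembrin is assumed to be available in high enantiomeric purity. Flavanone atoms are numbered O1, C2–C4, C4a, C5–C8, C8a; side-chain carbons are C1''–C8'' counted from the ring.

**Step 1**
Reactants: 1 (S)-pinocembrin [(2S)-5,7-dihydroxy-2-phenylchroman-4-one]
Product: 2 (2S)-5-hydroxy-2-phenyl-7-(triisopropylsilyloxy)chroman-4-one
Conditions: TIPSCl (1.05 equiv), imidazole, DMF, 0 °C
Reagents that add atoms: triisopropylsilyl chloride, CC(C)[Si](Cl)(C(C)C)C(C)C
Why: Silyl ether formation with a silyl chloride and imidazole should occur only at the free and more acidic 7-OH, because the 5-OH is tied up in a hydrogen bond to the C4 carbonyl and imidazole is too weak a base to open the flavanone ring or epimerise C2.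

**Step 2**
Reactants: 2 (2S)-5-hydroxy-2-phenyl-7-(triisopropylsilyloxy)chroman-4-one; 3 allyl alcohol
Product: 4 (2S)-5-(allyloxy)-2-phenyl-7-(triisopropylsilyloxy)chroman-4-one
Conditions: PPh3, DIAD, THF, 0 °C → rt
Reagents that add atoms: allyl alcohol (3), C=CCO
Why: Mitsunobu etherification works on the chelated 5-OH of 7-O-protected 5-hydroxyflavanones with primary alcohols, since the phenol is acidic enough to protonate the PPh3–DIAD betaine and the phenoxide then displaces the allyloxyphosphonium ion under near-neutral conditions that leave C2 alone.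

**Step 3**
Reactants: 4 (2S)-5-(allyloxy)-2-phenyl-7-(triisopropylsilyloxy)chroman-4-one
Product: 5 (2S)-6-allyl-5-hydroxy-2-phenyl-7-(triisopropylsilyloxy)chroman-4-one
Conditions: Eu(fod)3 (10 mol%), CHCl3, 70 °C (sealed tube)
Reagents that add atoms: none
Why: Aromatic Claisen rearrangement, accelerated by Eu(III) coordination to the C4 carbonyl and the ether oxygen, should deliver the allyl group to C6 because this is the only free position ortho to O5 (the other ortho carbon is the ring-fusion carbon C4a) and the C6 dienone tautomerises to the phenol faster than it can pass the allyl group on to C8.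

**Step 4**
Reactants: 5 (2S)-6-allyl-5-hydroxy-2-phenyl-7-(triisopropylsilyloxy)chroman-4-one
Product: 6 (2S)-6-allyl-5-(tert-butyldimethylsilyloxy)-2-phenyl-7-(triisopropylsilyloxy)chroman-4-one
Conditions: TBSOTf, 2,6-lutidine, CH2Cl2, −78 → 0 °C
Reagents that add atoms: tert-butyldimethylsilyl triflate, CC(C)(C)[Si](C)(C)OS(=O)(=O)C(F)(F)F
Why: Silylation with the highly electrophilic silyl triflate overcomes the hydrogen bond and the flanking substituents of the 5-OH, while 2,6-lutidine is too hindered and too weak to enolise the C4 ketone, so the phenol that could otherwise add to the later vinyl ether or consume ylide is masked.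

**Step 5**
Reactants: 6 (2S)-6-allyl-5-(tert-butyldimethylsilyloxy)-2-phenyl-7-(triisopropylsilyloxy)chroman-4-one; 7 2-methylbut-2-ene
Product: 8 (2S)-5-(tert-butyldimethylsilyloxy)-6-(3-methylbut-2-enyl)-2-phenyl-7-(triisopropylsilyloxy)chroman-4-one
Conditions: Grubbs II (5 mol%), 2-methylbut-2-ene (large excess), CH2Cl2, 40 °C (sealed tube)
Reagents that add atoms: 2-methylbut-2-ene (7), CC=C(C)C
Why: Olefin cross-metathesis of a terminal alkene with a large excess of 2-methylbut-2-ene is a standard way to turn an allyl into a prenyl group, and the trisubstituted product is too hindered to re-enter the catalytic cycle.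

**Step 6**
Reactants: 8 (2S)-5-(tert-butyldimethylsilyloxy)-6-(3-methylbut-2-enyl)-2-phenyl-7-(triisopropylsilyloxy)chroman-4-one
Product: 10 (2S)-5-(tert-butyldimethylsilyloxy)-6-(2-hydroxy-3-methylbut-3-enyl)-2-phenyl-7-(triisopropylsilyloxy)chroman-4-one (both C2'' epimers), via allylic hydroperoxide 9 (not isolated)
Conditions: O2, TPP (cat.), CH2Cl2, visible light, 0 °C; then PPh3, 0 °C → rt
Reagents that add atoms: dioxygen, O=O
Why: Schenck ene reaction of singlet oxygen with the trisubstituted prenyl alkene, in which abstraction of a methyl hydrogen shifts the double bond to C3''=C4'' and places the hydroperoxide on C2'', followed by phosphine reduction of the O–O bond; the new C2'' centre forms without control as both epimers, which is harmless because step 8 removes it, and the tertiary alcohol from abstraction at C1'' is separated by chromatography.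

**Step 7**
Reactants: 10 (2S)-5-(tert-butyldimethylsilyloxy)-6-(2-hydroxy-3-methylbut-3-enyl)-2-phenyl-7-(triisopropylsilyloxy)chroman-4-one (both C2'' epimers); 11 ethyl vinyl ether
Product: 12 (2S)-5-(tert-butyldimethylsilyloxy)-6-[3-methyl-2-(vinyloxy)but-3-enyl]-2-phenyl-7-(triisopropylsilyloxy)chroman-4-one (both C2'' epimers)
Conditions: Hg(OAc)2 (20 mol%), ethyl vinyl ether (solvent), reflux; filtration through basic alumina; unreacted 10 recycled
Reagents that add atoms: ethyl vinyl ether (11), C=COCC
Why: Mercury(II)-catalysed vinyl ether interchange (transetherification) proceeds by reversible alkoxymercuration of ethyl vinyl ether and is pulled towards the secondary allyl vinyl ether by the solvent excess, under conditions mild enough for the silyl ethers, the ketone and C2.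

**Step 8**
Reactants: 12 (2S)-5-(tert-butyldimethylsilyloxy)-6-[3-methyl-2-(vinyloxy)but-3-enyl]-2-phenyl-7-(triisopropylsilyloxy)chroman-4-one (both C2'' epimers)
Product: 13 (2S)-5-(tert-butyldimethylsilyloxy)-6-[(2E)-3-methyl-6-oxohex-2-enyl]-2-phenyl-7-(triisopropylsilyloxy)chroman-4-one
Conditions: PhMe (degassed), 130 °C, sealed tube, base-washed glassware
Reagents that add atoms: none
Why: Heating drives a concerted suprafacial [3,3]-sigmatropic shift through a chair-like six-membered transition state in which the C2''–O bond breaks, the terminal vinyl carbon bonds to C4'' (the new C4''–C5'' bond), the C3''=C4'' alkene moves to C2''=C3'' and the vinyl ether oxygen becomes the C6'' aldehyde. The closest known reaction type is the aliphatic Claisen rearrangement of vinyl ethers of secondary 2-methylallylic alcohols to (E)-trisubstituted γ,δ-unsaturated aldehydes. No ring is closed and no stereocentre is created; the C2'' carbinol centre is destroyed, so both epimers of 12 converge on one product. The selectivity needed is E over Z at C2''=C3'', and it is secured by the bulky arylmethyl group on C2'' (flanked by two ortho silyloxy groups), which prefers the pseudo-equatorial position of the chair and therefore ends up trans to C4'' across the new double bond; because the vinyl carbon carries only hydrogen this preference is strong but not absolute, and any Z isomer would be removed on AgNO3-impregnated silica. The step is thermal and neutral, so the base-sensitive C2 centre, both silyl ethers and the C4 ketone should pass through unchanged.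

**Step 9**
Reactants: 13 (2S)-5-(tert-butyldimethylsilyloxy)-6-[(2E)-3-methyl-6-oxohex-2-enyl]-2-phenyl-7-(triisopropylsilyloxy)chroman-4-one; 14 isopropyltriphenylphosphonium iodide
Product: 16 (2S)-5-(tert-butyldimethylsilyloxy)-6-[(2E)-3,7-dimethylocta-2,6-dienyl]-2-phenyl-7-(triisopropylsilyloxy)chroman-4-one, via isopropylidenetriphenylphosphorane 15 (not isolated)
Conditions: 14 (1.3 equiv), KHMDS (1.2 equiv), THF, 0 °C; then 13, −78 → −20 °C; sat. NH4Cl
Reagents that add atoms: isopropyltriphenylphosphonium iodide (14), CC(C)[P+](c1ccccc1)(c1ccccc1)c1ccccc1.[I-]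
Why: Wittig olefination with the unstabilised isopropylidene ylide, which at −78 °C should add to the unhindered aldehyde much faster than it attacks the hindered, electron-rich C4 aryl ketone or removes a C3 proton; the ylide is symmetrical, so no alkene geometry arises at C6''=C7''.

**Step 10**
Reactants: 16 (2S)-5-(tert-butyldimethylsilyloxy)-6-[(2E)-3,7-dimethylocta-2,6-dienyl]-2-phenyl-7-(triisopropylsilyloxy)chroman-4-one
Product: 17 (2S)-6-[(2E)-3,7-dimethylocta-2,6-dienyl]-5,7-dihydroxy-2-phenylchroman-4-one (CNP0201748.1)
Conditions: TBAF, AcOH (1:1), THF, 0 °C → rt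
Reagents that add atoms: none
Why: Fluoride-mediated cleavage of both aryl silyl ethers, which are activated by the ortho or para carbonyl group, with acetic acid buffering the liberated phenoxides so that the flavanone ring is not opened and C2 keeps its configuration, and with no strong acid that could cyclise the geranyl chain onto a phenol.

**Compound list**

1 | (S)-pinocembrin, (2S)-5,7-dihydroxy-2-phenylchroman-4-one | O=C1C[C@@H](c2ccccc2)Oc2cc(O)cc(O)c21 | starting material
2 | (2S)-5-hydroxy-2-phenyl-7-(triisopropylsilyloxy)chroman-4-one | O=C1C[C@@H](c2ccccc2)Oc2cc(O[Si](C(C)C)(C(C)C)C(C)C)cc(O)c21 | intermediate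
3 | allyl alcohol | C=CCO | starting material
4 | (2S)-5-(allyloxy)-2-phenyl-7-(triisopropylsilyloxy)chroman-4-one | O=C1C[C@@H](c2ccccc2)Oc2cc(O[Si](C(C)C)(C(C)C)C(C)C)cc(OCC=C)c21 | intermediate
5 | (2S)-6-allyl-5-hydroxy-2-phenyl-7-(triisopropylsilyloxy)chroman-4-one | O=C1C[C@@H](c2ccccc2)Oc2cc(O[Si](C(C)C)(C(C)C)C(C)C)c(CC=C)c(O)c21 | intermediate
6 | (2S)-6-allyl-5-(tert-butyldimethylsilyloxy)-2-phenyl-7-(triisopropylsilyloxy)chroman-4-one | O=C1C[C@@H](c2ccccc2)Oc2cc(O[Si](C(C)C)(C(C)C)C(C)C)c(CC=C)c(O[Si](C)(C)C(C)(C)C)c21 | intermediate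
7 | 2-methylbut-2-ene | CC=C(C)C | starting material
8 | (2S)-5-(tert-butyldimethylsilyloxy)-6-(3-methylbut-2-enyl)-2-phenyl-7-(triisopropylsilyloxy)chroman-4-one | O=C1C[C@@H](c2ccccc2)Oc2cc(O[Si](C(C)C)(C(C)C)C(C)C)c(CC=C(C)C)c(O[Si](C)(C)C(C)(C)C)c21 | intermediate
9 | (2S)-5-(tert-butyldimethylsilyloxy)-6-(2-hydroperoxy-3-methylbut-3-enyl)-2-phenyl-7-(triisopropylsilyloxy)chroman-4-one, both C2'' epimers | O=C1C[C@@H](c2ccccc2)Oc2cc(O[Si](C(C)C)(C(C)C)C(C)C)c(CC(OO)C(C)=C)c(O[Si](C)(C)C(C)(C)C)c21 | intermediate (not isolated)
10 | (2S)-5-(tert-butyldimethylsilyloxy)-6-(2-hydroxy-3-methylbut-3-enyl)-2-phenyl-7-(triisopropylsilyloxy)chroman-4-one, both C2'' epimers | O=C1C[C@@H](c2ccccc2)Oc2cc(O[Si](C(C)C)(C(C)C)C(C)C)c(CC(O)C(C)=C)c(O[Si](C)(C)C(C)(C)C)c21 | intermediate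
11 | ethyl vinyl ether | C=COCC | starting material
12 | (2S)-5-(tert-butyldimethylsilyloxy)-6-[3-methyl-2-(vinyloxy)but-3-enyl]-2-phenyl-7-(triisopropylsilyloxy)chroman-4-one, both C2'' epimers | O=C1C[C@@H](c2ccccc2)Oc2cc(O[Si](C(C)C)(C(C)C)C(C)C)c(CC(OC=C)C(C)=C)c(O[Si](C)(C)C(C)(C)C)c21 | intermediate
13 | (2S)-5-(tert-butyldimethylsilyloxy)-6-[(2E)-3-methyl-6-oxohex-2-enyl]-2-phenyl-7-(triisopropylsilyloxy)chroman-4-one | O=C1C[C@@H](c2ccccc2)Oc2cc(O[Si](C(C)C)(C(C)C)C(C)C)c(C/C=C(\C)CCC=O)c(O[Si](C)(C)C(C)(C)C)c21 | intermediate
14 | isopropyltriphenylphosphonium iodide | CC(C)[P+](c1ccccc1)(c1ccccc1)c1ccccc1.[I-] | starting material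
15 | isopropylidenetriphenylphosphorane | CC(C)=P(c1ccccc1)(c1ccccc1)c1ccccc1 | intermediate (not isolated)
16 | (2S)-5-(tert-butyldimethylsilyloxy)-6-[(2E)-3,7-dimethylocta-2,6-dienyl]-2-phenyl-7-(triisopropylsilyloxy)chroman-4-one | O=C1C[C@@H](c2ccccc2)Oc2cc(O[Si](C(C)C)(C(C)C)C(C)C)c(C/C=C(\C)CCC=C(C)C)c(O[Si](C)(C)C(C)(C)C)c21 | intermediate
17 | (2S)-6-[(2E)-3,7-dimethylocta-2,6-dienyl]-5,7-dihydroxy-2-phenylchroman-4-one (CNP0201748.1) | O=C1C[C@@H](c2ccccc2)Oc2cc(O)c(C/C=C(\C)CCC=C(C)C)c(O)c21 | target

**Step count**

Total step count: 10. Longest linear sequence: 10 steps, from 1 to 17.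

**Steps most likely to fail**

Step 6. Singlet oxygen may abstract a benzylic hydrogen at C1'' instead of a methyl hydrogen, which puts the oxygen on C3'' and the alkene in conjugation with ring A, and so lowers the share of the C2'' carbinol. The fallback builds the carbinol by C–C bond formation instead of C–H oxidation. It sets out from 6: Lemieux–Johnson cleavage of the allyl group (OsO4 cat., NaIO4, 2,6-lutidine, dioxane–H2O) would give the arylacetaldehyde (2S)-2-[5-(tert-butyldimethylsilyloxy)-4-oxo-2-phenyl-7-(triisopropylsilyloxy)chroman-6-yl]acetaldehyde F1. Nozaki–Hiyama–Kishi addition of 2-bromopropene (CrCl2, NiCl2 cat., DMF, rt) would then add the isopropenyl group to the aldehyde without base and without touching the C4 ketone. The fallback rejoins the route at 10, with the oxygen fixed on C2'' by construction.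

Step 7. The vinyl interchange is an equilibrium and may stall on the hindered secondary alcohol, and traces of acid may divert material into mixed acetals. The fallback replaces the equilibrium by an irreversible metal-catalysed vinyl transfer run in tandem with the rearrangement. It sets out from 10: with vinyl acetate, [Ir(cod)Cl]2 (cat.) and Na2CO3 in toluene at 100 °C the alcohol should be vinylated with loss of acetate, and at this temperature the vinyl ether 12 would rearrange in the same flask. The fallback rejoins the route at 13 and makes no new compound (F0).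

Step 9. The ylide may act as a base at C3, which would open the pyranone ring by β-elimination of the aryloxide and erode the configuration at C2, or it may add in part to the C4 ketone. The fallback installs the two terminal methyl groups without any strong base. It sets out from 13: Ramirez dibromo-olefination (CBr4, PPh3, 2,6-lutidine, CH2Cl2, 0 °C) is selective for aldehydes and would give the 1,1-dibromoalkene (2S)-5-(tert-butyldimethylsilyloxy)-6-[(2E)-7,7-dibromo-3-methylhepta-2,6-dienyl]-2-phenyl-7-(triisopropylsilyloxy)chroman-4-one F2. Twofold Negishi methylation (Me2Zn, Pd(PtBu3)2 cat., THF, rt → 50 °C) tolerates the ketone and would replace both bromines by methyl. The fallback rejoins the route at 16.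

**Further compounds**

F1 | step 6 | (2S)-2-[5-(tert-butyldimethylsilyloxy)-4-oxo-2-phenyl-7-(triisopropylsilyloxy)chroman-6-yl]acetaldehyde | O=C1C[C@@H](c2ccccc2)Oc2cc(O[Si](C(C)C)(C(C)C)C(C)C)c(CC=O)c(O[Si](C)(C)C(C)(C)C)c21
F0 | step 7 | none | none
F2 | step 9 | (2S)-5-(tert-butyldimethylsilyloxy)-6-[(2E)-7,7-dibromo-3-methylhepta-2,6-dienyl]-2-phenyl-7-(triisopropylsilyloxy)chroman-4-one | O=C1C[C@@H](c2ccccc2)Oc2cc(O[Si](C(C)C)(C(C)C)C(C)C)c(C/C=C(\C)CCC=C(Br)Br)c(O[Si](C)(C)C(C)(C)C)c21
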